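# Proposed total synthesis of CNP0240716.2 (22)

Atom labels used throughout (tricyclo[5.4.0.0(2,8)]undecane numbering of the target): C1 ketone α-bridgehead, C2 methylated quaternary carbon, C3 and C4 methylenes, C5 acyloxy carbon, C6 quaternary carbon (methyl and C12H2–O), C7 ring B methine, C8 allylic bridgehead, C9(methyl)=C10, C11 ketone. Ring A = C1, C2, C8, C9, C10, C11; ring B = C1, C2, C8, C7; ring C = C2, C3, C4, C5, C6, C7, C8.

## The problem

Target 22 is a longipinane diester: a cyclobutane (ring B) is shared by a cyclohexenone (ring A, ketone at C11, methyl on C9 of the C9=C10 alkene) and a cycloheptane (ring C), and ring C carries a methyl on C2, a methyl and an acyloxymethyl group (C12) on C6 and an acyloxy group on C5. Six contiguous stereocentres result (C1, C2, C5, C6, C7, C8), two of them quaternary. The four on ring B are locked together by the bridged geometry: once ring C exists and ring A is cis-fused to it at C2–C8, the C1–C7 bond can form in one way only, so the independent tasks are the C5/C6 pair, its relation to the face that carries ring A, and the absolute configuration. C5 and C6 are a carbinol next to a quaternary carbon that is flanked by a second oxidised carbon (C7), the reduced form of a 2,2-disubstituted 1,3-dione, so one enantioselective reduction can set both; the C6 methyl, if held axial on ring C, can then decide which face of ring C is attacked. The two angelate esters isomerise to the E (tiglate) esters with bases and nucleophilic catalysts and are Michael acceptors, the secondary one sits on a neopentyl-type carbon, the enone has acidic γ-hydrogens and the cyclobutane is strained, so the esters must come last and strong acid is best avoided once ring B is closed. The enabling feature is ring A: without the C1–C7 bond it is a cyclohexene with oxygen on C11 and a methyl on C9, the retron of a [4+2] addition of a 2-silyloxypenta-1,3-diene to the C8=C2 alkene of a ring C enone whose carbonyl is C7. That same C7 carbonyl, once reduced and sulfonylated, is the electrophile to which C1, the α′-carbon of the ring A ketone delivered by the diene, can be joined to close ring B.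

## Retrosynthesis

The last two disconnections are of the acyl C–O bonds: 22 goes back to the primary monoester 21 and angelic acid 20, and 21 to diol 19 and a second molecule of 20. Cutting here keeps the isomerisable Z esters out of every basic or organometallic step. Diol 19 already has the full skeleton and all six stereocentres. The forward reactions must acylate the primary hydroxyl first and then a hindered secondary hydroxyl, both without Z to E isomerisation.

Diol 19 is the deprotected form of acetonide 18, and in 18 the C1–C7 bond is cut to give enone mesylate 17. Of the four cyclobutane bonds this is the only one that neither ends at the quaternary C2 nor lies in ring C. C1 is α′ to the ring A ketone and C7 can carry a leaving group, so the bond is an intramolecular enolate alkylation. Compound 17 is a cis-fused 6–7 bicycle without the strained ring. The forward step needs α′-selective deprotonation and a C7 leaving group on the face opposite to C1.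

Compound 17 is traced to silyl enol ether 16, then to alcohol 15 and ketone 14. No skeletal bond is cut, but the order matters. The enone is unveiled only after C7 has been reduced, so that the ring C ketone is the only carbonyl present at the reduction. The silyl enol ether of 14 fixes the future alkene at C9=C10 and leaves C1 as the only α-methylene of the later ketone. The C7 configuration must come from a reduction that places the hydroxyl equatorial.

In 14 the bonds C1–C2 and C8–C9 are cut, leading to ring C enone 11 and diene 13. A Robinson-type annulation would place the ring A oxygen and methyl wrongly, and a separate conjugate addition and ring closure would need two steps. This cut forms the quaternary C2, the cis ring fusion and the regiodefined enol ether in one convergent step, and it uses the C7 carbonyl twice, first as activating group and later as electrophile. Enone 11 carries only the C5/C6 stereocentres. The forward reaction must give ortho/para regiochemistry, attack on the alkene face anti to the axial C6 methyl, and suprafacial delivery.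

Diene 13 is the silyl dienol ether of enone 12 (O–Si bond). The forward enolisation must take place at the methyl ketone terminus, not at the γ-position.

Enone 11 is simplified to 9 by removing the C2 methyl (conjugate-addition retron, via enol ether 10), and 9 to the saturated ketone 7 by removing the unsaturation (via enol ether 8). C6 is quaternary, so 7 can enolise only toward C8 and regiochemistry is not in question. The forward steps are a cuprate addition and two dehydrogenations of silyl enol ethers.

Acetonide 7 goes back to diol 6 and its silyl ether 5, and 5 to the achiral dione 4 by adding back one hydride equivalent (C5–H bond). Reduction of one of two enantiotopic carbonyls sets C5 and C6 together and fixes the absolute configuration of the whole route. The hydroxyl must end cis to the methyl and trans to the oxymethyl arm; reagent-controlled chemical reductions would approach anti to the larger arm and give the other diastereomer, which is why an enzyme is chosen.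

Dione 4 is the silyl ether of 3; 3 is cut at C6–C12 (aldol retron) to 2, and 2 at the C6–methyl bond (alkylation retron) to commercial cycloheptane-1,3-dione 1. The oxygenated one-carbon unit is introduced by aldol addition because that can only bond at carbon, whereas alkoxymethyl halides tend to O-alkylate dione enolates.

## Roads not taken

Alternative 1: The cut removes three ring bonds at once (C6–C7, C1–C7 and C2–C8) and traces the carbon skeleton to farnesyl diphosphate A1. In the forward sense a magnesium-dependent class 1 terpene cyclase (a longipinene synthase) would ionise A1 and fold it into α-longipinene A2 of the target's ring configuration, setting C1, C2, C7 and C8 in one enzymatic step.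
- Merits: the whole tricyclic skeleton arises in a single step from a fermentable precursor, with no hindered displacement and no cycloaddition to worry about.
- Weak points: A2 has no oxygen. The C11 ketone could come from allylic oxidation, a known reaction type on such alkenes. O5 and O12, however, need hydroxylation of an unactivated ring methylene and of one of two diastereotopic methyl groups on C6, with the correct configuration at C5 and C6. No general chemical reagent does this, so further oxidising enzymes would have to be found or engineered, as would a cyclase of the right enantioselectivity.
- Comparison: for building the skeleton this road is clearly shorter than the chosen plan (one step against the thirteen needed to reach 18). The chosen plan sets against it that every oxygen enters with a building block (O5 with 1, O12 with the aldol partner, O11 with 13) and that every step is a known laboratory reaction type.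

Alternative 2: The cut goes through ring B as C1–C7 plus C2–C8, a crossed [2+2] retron with C7 as a cyclobutanone carbonyl. In the forward sense an unsaturated amide would be activated with a triflating agent and a hindered pyridine base to a keteniminium ion. Its central carbon (C7) would bond to the alkene CH (C1) and its α-carbon (C8) to the methylated alkene carbon (C2), and hydrolysis would give bicyclo[3.1.1]heptanone A3 with rings A and B in place.
- Merits: the strained ring is made by a cycloaddition that is insensitive to the steric hindrance that burdens a displacement; the precursor is acyclic; the crossed regiochemistry follows from the tertiary cationic character at C2.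
- Weak points: A3 lacks ring C and has C7 as a ketone. The seven-membered ring would have to be closed onto a cyclobutanone carbon by forming C5–C6 and C6–C7, creating the quaternary C6 and the C5 carbinol late with no strong controlling element. The exocyclic methylene would need isomerisation and oxidation to the enone. The absolute configuration would rest on a chiral amine auxiliary, since the precursor has no stereocentre.
- Comparison: for ring B this road is better than the chosen plan, which must accept a displacement at a hindered secondary carbon. The chosen plan sets against it a catalytic enzymatic source of absolute configuration, C5 and C6 in place from step 4 and used to relay all later stereochemistry, a ring C that never has to be closed, and a shorter path after the key step.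

Alternative 3: The cut is the cyclobutane bond C2–C8 at the quaternary carbon. In the forward sense a strong Lewis acid would ionise a tertiary C2–Cl bond on ring C, and the γ-carbon (C8) of a ring A silyl dienol ether would capture the cation, closing ring B and giving enone carbonate A4 directly.
- Merits: cation chemistry is indifferent to congestion at C2, needs no stereodefined leaving group at C7 and no separate dehydrogenation. A4 corresponds to 18 with a carbonate in place of the acetonide, so the endgame would be the same.
- Weak points: closing a cyclobutane by cation capture runs against the usual direction of pinane chemistry, in which the four-membered ring opens to exactly this kind of tertiary cation under Lewis acids. The cation can also lose a proton or rearrange, and the dienol ether can react at its α-carbon (C10), which would close a different four-membered ring. The cyclisation substrate is no easier to assemble than 17.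
- Comparison: it avoids the two weakest points of the chosen plan (the configuration of the C7 carbinol and the displacement at a neopentyl-type secondary carbon) and is better in those respects. The chosen plan sets against it an irreversible, base-mediated closure under conditions in which the strained product is stable, and a cyclisation substrate made by a stereocontrolled cycloaddition.

Key step: step 9

## Remarks on the chemistry (assumptions)

- The ketoreductase of step 4 is taken to be a panel enzyme, identified by screening, that forms the (R)-carbinol at C5 and reduces the carbonyl whose choice makes C6 (S).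
- Enol ether 10 is expected as a mixture of C2 epimers, and 14–16 as the endo isomer (9-methyl cis to C7). Both centres become trigonal later (steps 7 and 12), so neither has to be controlled.

## Route

Step 1
Reactants: 1 cycloheptane-1,3-dione
Product: 2 2-methylcycloheptane-1,3-dione
Conditions: MeI, K2CO3, acetone, reflux
Reagents that add atoms: iodomethane, CI
Why: C-Alkylation of a 1,3-dione enolate; this dione is largely diketonic and behaves like an open-chain β-diketone, so methylation at the doubly activated carbon is the expected course. No stereocentre is formed.

Step 2
Reactants: 2 2-methylcycloheptane-1,3-dione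
Product: 3 2-(hydroxymethyl)-2-methylcycloheptane-1,3-dione
Conditions: aq. CH2O (37%), KHCO3 (cat.), THF/H2O, rt
Reagents that add atoms: formaldehyde, C=O
Why: Base-catalysed aldol addition (hydroxymethylation) of the activated methine; bond formation can only occur at carbon, and the quaternary product cannot react further. The product is achiral, with C6 a prochiral centre.

Step 3
Reactants: 3 2-(hydroxymethyl)-2-methylcycloheptane-1,3-dione
Product: 4 2-[(tert-butyldimethylsilyloxy)methyl]-2-methylcycloheptane-1,3-dione
Conditions: TBSCl, imidazole, CH2Cl2, 0 °C to rt
Reagents that add atoms: tert-butyldimethylsilyl chloride, CC(C)(C)[Si](C)(C)Cl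
Why: Standard silylation of a primary alcohol under weakly basic conditions; it blocks retro-aldol loss of formaldehyde during the buffered enzymatic step.

Step 4
Reactants: 4 2-[(tert-butyldimethylsilyloxy)methyl]-2-methylcycloheptane-1,3-dione
Product: 5 (2S,3R)-2-[(tert-butyldimethylsilyloxy)methyl]-3-hydroxy-2-methylcycloheptan-1-one
Conditions: ketoreductase (R-selective, from a screening panel), NADP+ (cat.), i-PrOH, phosphate buffer pH 7, DMSO (5%), 30 °C
Reagents that add atoms: none
Why: Enzymatic desymmetrisation of a prochiral 2,2-disubstituted cyclic 1,3-dione by monoreduction, a known reaction type for five- to seven-membered diones. The enzyme selects one enantiotopic carbonyl and one face, which sets C6 (S) and C5 (R) together, with the hydroxyl cis to the methyl and trans to the silyloxymethyl arm; over-reduction is limited by reaction time.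

Step 5
Reactants: 5 (2S,3R)-2-[(tert-butyldimethylsilyloxy)methyl]-3-hydroxy-2-methylcycloheptan-1-one
Product: 7 acetonide of (2S,3R)-3-hydroxy-2-(hydroxymethyl)-2-methylcycloheptan-1-one (trans-fused 1,3-dioxane), via diol 6 (not isolated)
Conditions: CSA (cat.), MeOH, 0 °C to rt; concentrate; Me2C(OMe)2, acetone, rt
Reagents that add atoms: 2,2-dimethoxypropane, COC(C)(C)OC
Why: Acid-catalysed methanolysis of the primary silyl ether followed by acetonide formation through transacetalisation. The trans-1,3-diol gives a trans-fused dioxane, which holds C12 and O5 equatorial and the C6 methyl axial on ring C; no stereocentre changes.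

Step 6
Reactants: 7 acetonide of (2S,3R)-3-hydroxy-2-(hydroxymethyl)-2-methylcycloheptan-1-one
Product: 9 acetonide of (6R,7S)-6-hydroxy-7-(hydroxymethyl)-7-methylcyclohept-2-en-1-one, via trimethylsilyl enol ether 8 (not isolated)
Conditions: LiN(i-Pr)2, THF, −78 °C; Me3SiCl; then Pd(OAc)2, MeCN, rt
Reagents that add atoms: none
Why: Saegusa–Ito dehydrogenation; the ketone can enolise only toward C8 because C6 is quaternary, the silyl enol ether is palladated by divalent palladium and β-hydride elimination gives the C8=C2 enone.

Step 7
Reactants: 9 acetonide of (6R,7S)-6-hydroxy-7-(hydroxymethyl)-7-methylcyclohept-2-en-1-one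
Product: 11 acetonide of (6R,7S)-6-hydroxy-7-(hydroxymethyl)-3,7-dimethylcyclohept-2-en-1-one (ring C β-methyl enone), via trimethylsilyl enol ether 10 (not isolated)
Conditions: Me2CuLi, Me3SiCl, THF, −78 °C; then Pd(OAc)2, MeCN, rt
Reagents that add atoms: lithium dimethylcuprate, [Li+].C[Cu-]C
Why: Conjugate addition of the Gilman cuprate with silyl chloride trapping places the methyl on C2 and gives the enol ether regiospecifically. A second Saegusa–Ito oxidation restores the C8=C2 alkene, now trisubstituted, and removes the transient C2 stereocentre.

Step 8
Reactants: 12 (E)-pent-3-en-2-one
Product: 13 (E)-2-(tert-butyldimethylsilyloxy)penta-1,3-diene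
Conditions: TBSOTf, Et3N, Et2O, 0 °C
Reagents that add atoms: tert-butyldimethylsilyl trifluoromethanesulfonate, CC(C)(C)[Si](C)(C)OS(=O)(=O)C(F)(F)F
Why: Soft enolisation (silyl triflate and amine) of the enone at its α′-methyl group gives the cross-conjugated 2-silyloxydiene; the E alkene is untouched.

Step 9
Reactants: 11 ring C β-methyl enone acetonide; 13 (E)-2-(tert-butyldimethylsilyloxy)penta-1,3-diene
Product: 14 cis-fused ring A/ring C ketone: C7 ketone, C10=C11 tert-butyldimethylsilyl enol ether, 2- and 9-methyl, O5/O12 acetonide; H-8 and 2-methyl cis on the 6-methyl face, ring A on the C12 face, 9-methyl cis to C7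
Conditions: EtAlCl2 (1.5 equiv), 13 (3 equiv), PhMe/CH2Cl2, −78 to −20 °C; Et3N, aq. NaHCO3
Reagents that add atoms: none
Why: EtAlCl2 binds the C7 carbonyl of 11 and lowers the enone LUMO; the nucleophilic CH2 terminus of 13 (C1) bonds to the β-carbon C2 and the methyl-bearing terminus (C9) to the α-carbon C8 in a concerted but strongly asynchronous [4+2] addition, at its limit a Mukaiyama–Michael addition followed by closure of the aluminium enolate onto the silyloxyallyl cation. The closest known reaction type is the Lewis-acid-promoted Diels–Alder reaction of 2-silyloxydienes with β-methyl cycloalkenones, which gives cis-fused bicyclic ketones with an angular methyl. Ring A (C2, C1, C11, C10, C9, C8) closes as a six-membered ring by intermolecular cycloaddition, both bonds being made on the same face of the C8=C2 alkene. The regiochemistry needed (silyloxy carbon para and diene methyl ortho to the C7 carbonyl) is favoured by both diene substituents, which polarise the diene in the same sense. C2 and C8 are set by the face of attack: the trans-fused acetonide holds the C6 methyl axial and syn-axial to the lower face of C8, so the diene should add to the face that carries C12, and suprafacial addition makes H-8 and the 2-methyl cis. C9 follows from the E geometry of the diene and an endo orientation of the C7 carbonyl (9-methyl cis to C7); this centre is erased in step 12 and need not be controlled. The alkylaluminium halide also scavenges protons, which protects the silyl enol ether needed later as the handle for the ring A enone.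

Step 10
Reactants: 14 cis-fused ring A/ring C ketone silyl enol ether
Product: 15 C7 alcohol of 14 with the hydroxyl on the 6-methyl face (trans to C9 and to C12, anti to ring A)
Conditions: Li, NH3(l)/THF, t-BuOH, −78 °C; NH4Cl
Reagents that add atoms: none
Why: Dissolving-metal reduction of a hindered ring ketone gives mainly the more stable carbinol; with the C6 methyl axial, the equatorial position at C7 lies on the 6-methyl face, trans to C9 and away from the axial C1 methylene, which is the configuration needed for rear-side attack by C1. Solvated electrons do not reduce the isolated silyl enol ether or the acetonide.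

Step 11
Reactants: 15 C7 alcohol
Product: 16 C7 methanesulfonate of 15
Conditions: MsCl, Et3N, CH2Cl2, 0 °C
Reagents that add atoms: methanesulfonyl chloride, CS(=O)(=O)Cl
Why: Sulfonylation through sulfene is fast even for hindered secondary alcohols and retains the C7 configuration; the silyl enol ether tolerates the amine-buffered conditions.

Step 12
Reactants: 16 C7 methanesulfonate
Product: 17 ring A enone mesylate (C11 ketone, C9=C10 alkene with 9-methyl, C7 mesylate unchanged)
Conditions: Pd(OAc)2, DMSO/MeCN, 40 °C
Reagents that add atoms: none
Why: Saegusa–Ito oxidation of the regiodefined silyl enol ether: palladation at C10 and syn β-hydride elimination of H-9 give the enone with the methyl on its β-carbon and remove the C9 stereocentre; the mesylate is inert to divalent palladium.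

Step 13
Reactants: 17 ring A enone mesylate
Product: 18 (1R,2R,5R,6S,7S,8R)-2,6,9-trimethyl-11-oxotricyclo[5.4.0.0(2,8)]undec-9-ene with O5 and O12 bridged as the acetonide
Conditions: KN(SiMe3)2, THF, −78 °C (inverse addition), then to rt
Reagents that add atoms: none
Why: Kinetic deprotonation of the enone at the α′-methylene C1 gives the cross-conjugated enolate, and intramolecular enolate alkylation (4-exo-tet) follows, C1 held axial on C2 displacing the C7 mesylate from the rear; this is the known keto-sulfonate closure of cyclobutanes in bridged terpenes. C7 is set by the inversion and C1 by the bridged geometry, which allows only one mode of closure.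

Step 14
Reactants: 18 tricyclic enone acetonide
Product: 19 (1R,2R,5R,6S,7S,8R)-5-hydroxy-6-(hydroxymethyl)-2,6,9-trimethyltricyclo[5.4.0.0(2,8)]undec-9-en-11-one
Conditions: AcOH/H2O (4:1), 40 °C
Reagents that add atoms: none
Why: Acid-catalysed acetal hydrolysis; the alkene next to the cyclobutane is part of an electron-poor enone, so protonation and ring opening are much less likely than for an isolated alkene, and dilute acetic acid is mild.

Step 15
Reactants: 19 tricyclic enone diol; 20 angelic acid [(Z)-2-methylbut-2-enoic acid]
Product: 21 primary (O12) mono[(Z)-2-methylbut-2-enoate] of 19, with the C5 hydroxyl free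
Conditions: 20 (1.1 equiv), 2,4,6-Cl3C6H2COCl, Et3N, PhMe, rt; then 19, 40 °C
Reagents that add atoms: none
Why: Yamaguchi-type esterification through the 2,4,6-trichlorobenzoyl mixed anhydride without a nucleophilic catalyst; the alcohol attacks the angeloyl carbonyl because the aroyl carbonyl is screened by its two ortho chlorines. With about one equivalent at moderate temperature the primary hydroxyl should react well before the secondary one, which is flanked by the quaternary C6; the Z geometry is kept and no stereocentre is touched.

Step 16
Reactants: 21 primary monoangelate; 20 angelic acid [(Z)-2-methylbut-2-enoic acid]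
Product: 22 CNP0240716.2, the 5,12-bis[(Z)-2-methylbut-2-enoate] of 19
Conditions: 20 (3 equiv), 2,4,6-Cl3C6H2COCl, Et3N, PhMe, rt; then 21, 80 °C
Reagents that add atoms: none
Why: The same mixed-anhydride esterification in hot toluene, conditions under which hindered secondary alcohols are converted into Z-2-methylbut-2-enoates without isomerisation to the E esters because no nucleophilic catalyst is present. Only the C5 hydroxyl is free in 21, so chemoselectivity is not in question, and no stereocentre is touched.

## Compound list

1 | cycloheptane-1,3-dione | O=C1CCCCC(=O)C1 | starting material
2 | 2-methylcycloheptane-1,3-dione | CC1C(=O)CCCCC1=O | intermediate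
3 | 2-(hydroxymethyl)-2-methylcycloheptane-1,3-dione | CC1(CO)C(=O)CCCCC1=O | intermediate
4 | 2-[(tert-butyldimethylsilyloxy)methyl]-2-methylcycloheptane-1,3-dione | CC1(CO[Si](C)(C)C(C)(C)C)C(=O)CCCCC1=O | intermediate
5 | (2S,3R)-2-[(tert-butyldimethylsilyloxy)methyl]-3-hydroxy-2-methylcycloheptan-1-one | CC(C)(C)[Si](C)(C)OC[C@]1(C)C(=O)CCCC[C@H]1O | intermediate
6 | (2S,3R)-3-hydroxy-2-(hydroxymethyl)-2-methylcycloheptan-1-one | OC[C@]1(C)C(=O)CCCC[C@H]1O | intermediate (not isolated)
7 | acetonide of 6 (trans-fused 2,2-dimethyl-1,3-dioxane across O5/O12; C7 ketone) | CC1(C)OC[C@]2(C)C(=O)CCCC[C@H]2O1 | intermediate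
8 | trimethylsilyl enol ether of 7 (C7–OSiMe3, C7=C8) | CC1(C)OC[C@]2(C)C(O[Si](C)(C)C)=CCCC[C@H]2O1 | intermediate (not isolated)
9 | acetonide of (6R,7S)-6-hydroxy-7-(hydroxymethyl)-7-methylcyclohept-2-en-1-one | CC1(C)OC[C@]2(C)C(=O)C=CCC[C@H]2O1 | intermediate
10 | trimethylsilyl enol ether from cuprate addition to 9 (C7–OSiMe3, C7=C8, 2-methyl; mixture of C2 epimers) | CC1(C)OC[C@]2(C)C(O[Si](C)(C)C)=CC(C)CC[C@H]2O1 | intermediate (not isolated)
11 | acetonide of (6R,7S)-6-hydroxy-7-(hydroxymethyl)-3,7-dimethylcyclohept-2-en-1-one (ring C β-methyl enone) | CC1(C)OC[C@]2(C)C(=O)C=C(C)CC[C@H]2O1 | intermediate
12 | (E)-pent-3-en-2-one | C/C=C/C(C)=O | starting material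
13 | (E)-2-(tert-butyldimethylsilyloxy)penta-1,3-diene | C=C(O[Si](C)(C)C(C)(C)C)/C=C/C | intermediate
14 | cis-fused ring A/ring C ketone: C7 ketone, C10=C11 TBS enol ether, 2- and 9-methyl, O5/O12 acetonide; H-8 and 2-methyl on the 6-methyl face, ring A on the C12 face, 9-methyl cis to C7 | CC1(C)OC[C@]2(C)C(=O)[C@@H]3[C@H](C)C=C(O[Si](C)(C)C(C)(C)C)C[C@]3(C)CC[C@H]2O1 | intermediate
15 | C7 alcohol of 14, hydroxyl on the 6-methyl face (trans to C9 and C12) | CC1(C)OC[C@]2(C)[C@@H](O)[C@@H]3[C@H](C)C=C(O[Si](C)(C)C(C)(C)C)C[C@]3(C)CC[C@H]2O1 | intermediate
16 | C7 methanesulfonate of 15 | CC1(C)OC[C@]2(C)[C@@H](OS(C)(=O)=O)[C@@H]3[C@H](C)C=C(O[Si](C)(C)C(C)(C)C)C[C@]3(C)CC[C@H]2O1 | intermediate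
17 | ring A enone mesylate (C11 ketone, C9=C10, 9-methyl; C7 mesylate; O5/O12 acetonide) | CC1(C)OC[C@]2(C)[C@@H](OS(C)(=O)=O)[C@@H]3C(C)=CC(=O)C[C@]3(C)CC[C@H]2O1 | intermediate
18 | (1R,2R,5R,6S,7S,8R)-2,6,9-trimethyl-11-oxotricyclo[5.4.0.0(2,8)]undec-9-ene-5,12-diol acetonide | CC1(C)OC[C@]2(C)[C@@H]3[C@H]4C(=O)C=C(C)[C@@H]3[C@@]4(C)CC[C@H]2O1 | intermediate
19 | (1R,2R,5R,6S,7S,8R)-5-hydroxy-6-(hydroxymethyl)-2,6,9-trimethyltricyclo[5.4.0.0(2,8)]undec-9-en-11-one | OC[C@]1(C)[C@@H]2[C@H]3C(=O)C=C(C)[C@@H]2[C@@]3(C)CC[C@H]1O | intermediate
20 | angelic acid, (Z)-2-methylbut-2-enoic acid | C/C=C(/C)C(=O)O | starting material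
21 | primary (O12) monoangelate of 19 | C/C=C(/C)C(=O)OC[C@]1(C)[C@@H]2[C@H]3C(=O)C=C(C)[C@@H]2[C@@]3(C)CC[C@H]1O | intermediate
22 | CNP0240716.2: [(1R,2R,5R,6S,7S,8R)-2,6,9-trimethyl-5-[(Z)-2-methylbut-2-enoyl]oxy-11-oxotricyclo[5.4.0.0(2,8)]undec-9-en-6-yl]methyl (Z)-2-methylbut-2-enoate | C/C=C(/C)C(=O)OC[C@]1(C)[C@@H]2[C@H]3C(=O)C=C(C)[C@@H]2[C@@]3(C)CC[C@H]1OC(=O)/C(C)=C\C | target

## Step count and least certain steps

Total: 16 steps. Longest linear sequence: 15 steps (steps 1–7 and 9–16, from 1); the diene branch is one step (step 8).

Step 9 (key step). The enone is β,β-disubstituted, flanked by a quaternary carbon and part of a seven-membered ring, so the cycloaddition may be too slow at temperatures at which the diene and the acetonide survive the aluminium Lewis acid. Facial selectivity could also leak if the axial methyl screens the lower face less than expected. Fallback: the two bonds would be made in separate polar steps. Setting out from 11 and 13, catalytic Tf2NH (which generates the silyl triflimide in the flask) in CH2Cl2 at −78 °C should stop at the Mukaiyama–Michael stage and give the ring C silyl enol ether carrying the (E)-2-oxopent-3-enyl chain on C2, F1. In a second operation (fresh catalyst, −40 to 0 °C) C8 of F1 would add to C9 with transfer of the silyl group to O11, which returns to the route at 14.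

Step 4. The enzyme may reduce the other enantiotopic carbonyl or the other face, or turn over the lipophilic silyl ether slowly; a reagent-controlled chemical reduction would not help, since hydride would approach anti to the larger arm and give the cis ketol. Fallback: relative and absolute configuration would be set separately. Setting out from 3, hydroxyl-directed reduction with Me4NBH(OAc)3 (MeCN/AcOH, −20 °C) should deliver hydride from the hydroxymethyl face to one carbonyl and give the trans ketol diol as a racemate, that is 6 together with the enantiomeric diol F2. A lipase with vinyl acetate, screened to acylate the primary hydroxyl of the unwanted enantiomer, would convert F2 into the primary acetate F3, and the unreacted diol would rejoin the route at 6 (second stage of step 5).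

Step 10. The reduction may not follow the thermodynamic preference assumed for this hindered ketone, the basic medium may epimerise C8 before reduction, or the silyl enol ether may be cleaved by alkoxide. Fallback: kinetic, reagent-approach control with recycling. Setting out from 14, LiAlH4 (Et2O, −78 °C) would give 15 together with the C7-epimeric alcohol F4. The two would be separated, F4 oxidised back to 14 with Dess–Martin periodinane (NaHCO3 buffer) and resubmitted, and the route would be rejoined at 15.

Step 13. Displacement at a secondary carbon next to the quaternary C6 may be slow enough for other processes to take over: equilibration to the γ-dienolate followed by alkylation at C10, vinylogous elimination of the mesylate toward C8, or deprotonation of the mesyl methyl group. Fallback: the nucleophile would be fixed regiochemically before cyclisation and released without strong base. Setting out from 17, LiN(i-Pr)2 with Me3SiCl present (THF, −78 °C) should give the cross-conjugated trimethylsilyl dienol ether F5 (C1=C11–OSiMe3), which can be isolated and its regiochemistry checked. Anhydrous fluoride, Bu4N[Ph3SiF2] in THF/DMF, would then unmask the ammonium enolate, which should cyclise and return to the route at 18.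

Step 16. Acylation of the neopentyl-type C5 hydroxyl of 21 may be very slow, and prolonged heating raises the chance of Z to E isomerisation of the ester already in place. Fallback: the alkoxide would be acylated instead of the neutral alcohol. Setting out from 21, LiN(SiMe3)2 (1 equiv, THF, −78 °C) followed by angelic anhydride F6 (made from 20 with dicyclohexylcarbodiimide) would acylate O5 at low temperature without an amine base, returning to the route at 22.

## Further compounds

F1 | step 9 | ring C tert-butyldimethylsilyl enol ether (C7–OTBS, C7=C8) carrying the (E)-2-oxopent-3-enyl chain on C2, O5/O12 acetonide | CC1(C)OC[C@]2(C)C(O[Si](C)(C)C(C)(C)C)=C[C@](C)(CC(=O)/C=C/C)CC[C@H]2O1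
F2 | step 4 | (2R,3S)-3-hydroxy-2-(hydroxymethyl)-2-methylcycloheptan-1-one (enantiomer of 6) | OC[C@@]1(C)C(=O)CCCC[C@@H]1O
F3 | step 4 | primary acetate of F2 | CC(=O)OC[C@@]1(C)C(=O)CCCC[C@@H]1O
F4 | step 10 | C7 epimer of 15 (hydroxyl on the ring A face) | CC1(C)OC[C@]2(C)[C@H](O)[C@@H]3[C@H](C)C=C(O[Si](C)(C)C(C)(C)C)C[C@]3(C)CC[C@H]2O1
F5 | step 13 | cross-conjugated trimethylsilyl dienol ether of 17 (C1=C11–OSiMe3, C9=C10; C7 mesylate) | CC1(C)OC[C@]2(C)[C@@H](OS(C)(=O)=O)[C@@H]3C(C)=CC(O[Si](C)(C)C)=C[C@]3(C)CC[C@H]2O1
F6 | step 16 | angelic anhydride, (Z)-2-methylbut-2-enoic anhydride | C/C=C(/C)C(=O)OC(=O)/C(C)=C\C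
A1 | alternative 1 | (2E,6E)-farnesyl diphosphate | CC(C)=CCC/C(C)=C/CC/C(C)=C/COP(=O)(O)OP(=O)(O)O
A2 | alternative 1 | α-longipinene (enantiomer with the ring configuration of the target) | CC1(C)[C@@H]2[C@H]3CC=C(C)[C@@H]2[C@@]3(C)CCC1
A3 | alternative 2 | 7-[3-(tert-butyldimethylsilyloxy)propyl]-7-methyl-2-methylidenebicyclo[3.1.1]heptan-6-one | O=C1[C@H]2CCC(=C)[C@@H]1[C@@]2(C)CCCO[Si](C)(C)C(C)(C)C
A4 | alternative 3 | tricyclic enone cyclic carbonate (carbonate analogue of 18) | O=C1OC[C@]2(C)[C@@H]3[C@H]4C(=O)C=C(C)[C@@H]3[C@@]4(C)CC[C@H]2O1
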